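Late in the run I expected little to watch: the half-life of Sub, 1.36 h, is far shorter than the 15 d of the flask, so Tgt3 forms in the first hours.

Sub 0.010 M; Rea2 8.00 mM (fed, over 1.5 h); Tsp 0.37 mM (held); time 15 d

    Sub → Imd (k1 = 0.510 /h)
    Rea + Imd → Tgt2 (k2 = 24700 /M/h)
    Rea2 + Imd → Tgt3 (k3 = 13700 /M/h)
    Imd → Tgt (k4 = 14.8 /h)
    Tsp ⇌ Rea, rate k5*(csat - [Rea]) (k5 = 0.972 /h, csat = 0.37 mM)

- at the start none of Rea is dissolved
- the reaction counts as stopped when no species that holds the Sub changes by six tenths of a point or more over the second half of the time
- run time (flask): 15 d

1. which holds at 15 d: what has brought the reaction to rest, or that it has not come to rest (forward and back rates have come level / Rea2 has run out first / all of Sub has reacted / it is still moving)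
2. how much Tgt2 there is at 15 d, in percent of the Sub charged
3. how much Tgt3 there is at 15 d, in percent of the Sub charged

You asked for a quick number, and your hunch was that Tgt3 in the flask reaches the ceiling of the charges, 80.0% of Sub. I reckoned lower. Imd leaves far faster than it forms, 14.8 /h against 0.510 /h, so each Imd takes its exit at the [Rea2] of that moment. I replaced the curve of [Rea2] by one mean. Weighted by the decay of Sub, the feed had delivered 69.9% of the charge when Imd forms, or 5.59 mM. From this I took half of the Rea2 spent by the end. I put [Rea] at 0.37 mM, which gave the other exits 23.9 /h together. That gave 59.8% for the mean capture share, the part of Imd that Rea2 takes at its mean concentration, here 2.60 mM, at 13700 /M/h against those exits; this share is the selectivity of the branch point. But Rea starts at none, so I checked the error by repeating the reckoning without Rea, which gave 67.3%. I committed to 59.8%, with 67.3% as the other edge.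

The forecast gave all of Sub has reacted, 8% of Tgt2 and 62% of Tgt3, with Rea2 left over since it “outcompetes the other routes only in part”. The simulation of the flask gave all of Sub has reacted, 6.90% of Tgt2 and 62.6% of Tgt3, with 22% of the Rea2 left at 15.0 d.

That Tgt3 stands 2.8 percentage points above my share and below 67.3%. The neighbouring flask has 0.0032 M of Rea2 and the same Sub. The same reckoning put its weighted feed at 2.24 mM and its mean capture share at 29.9%. The neighbouring flask gave 30.9% of Tgt3 and 11.3% of Tgt2, and Tgt held the most of its Sub, 57.9%.

The numbers were drawn at random within sensible limits, and the outcome is calculated.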